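**Remark on the chemistry:** the target has no stereogenic element (each C2 carries two methyl groups), so it is achiral. The requirement of a single enantiomer therefore needs no stereocontrol, and the SMILES carries no stereodescriptors.

## Structural features

The target is a dihydrochalcone in which two 2,2-dimethylchroman units are joined C6 to C6 through a three-carbon chain, Ar–C(=O)–CH2–CH2–Ar′. The A-ring chroman carries the ketone at C6 with free hydroxyls on both flanking carbons, C5 and C7. This ring is therefore an acylphloroglucinol whose third oxygen is the pyran oxygen O1, para to the acyl group, and C8 is its only aromatic C–H. The B-ring chroman bears nothing but the chain at C6 (para to its O1) and is a plain, electron-rich alkyl aryl ether. There are no stereocentres, so none adjoin, and every selectivity problem is regiochemical. The fragile elements are the two electron-rich arenes (oxidation), the tertiary O1–C2 ether bonds (ionisation by strong acids), the benzylic C4 methylenes, the enolisable CH2 next to the ketone and, once formed, the chelated 2,6-dihydroxyaryl ketone. The real difficulty is the A-ring pattern: fusing a pyran onto an acylphloroglucinol, or acylating a 5,7-dioxygenated chroman, can give the 6-acyl or the 8-acyl isomer. The key step exploits the fact that the two hydroxylated carbons C5 and C7 are exactly the two positions ortho to the C6 carbonyl. Without these oxygens the molecule is a ketone made of two identical chromans, and the carbonyl oxygen can deliver a metal to C5–H and C7–H.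

## Logic of the disconnections

**12 ⇒ 9 (through 11 and 10).** The two aryl C–O bonds at C5 and C7 of the A ring are cut. Both lie ortho to the C6 carbonyl, and their removal leaves two identical chroman units, so the 6-acyl versus 8-acyl question disappears from the rest of the synthesis. The gain is the loss of two heteroatom substituents and of all phenol protection. The forward step must oxygenate twice, the second time at the carbon crowded by C4, must leave C8 and the whole B ring alone, and must keep the new oxygens masked as esters (10, 11) until work-up. The ketone of 9 is kept as the directing group; a stronger nitrogen director would cost two extra steps and a difficult unmasking.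

**9 ⇒ 7 + 4 (through 8).** The bond between the carbonyl carbon and C6 of the A ring is cut. C6 is para to the ring oxygen of 4, the natural site for an electrophile, and the cut divides the molecule into two halves of similar size. The forward acylation must beat cyclisation of the activated acid 8 onto its own ring, must go para and not ortho to oxygen, and must use an acid mild enough for the tertiary ethers.

**7 ⇒ 5 + 2 (through 6).** The aryl C4a–C4 bond and the O1–C2 bond of the B-ring pyran are cut, removing a five-carbon unit. The phenol of 5 is para-substituted, so only the ortho positions are open and one regioisomer can form. Both fragments are commercial. The forward step needs the carboxyl group to come through an acid-catalysed alkylation, and 6 must close in the Markovnikov sense.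

**4 ⇒ 1 + 2 (through 3).** The same two bonds are cut on the A-ring pyran. The gain is two bulk chemicals. The forward step must alkylate ortho rather than para on an unsubstituted phenol and must stop after one annulation.

## Other disconnections considered

**Alternative 1:** The cut removes, on each aromatic ring, the aryl C–C bond to C4 and the O1–C2 bond, so both pyrans fall away. What remains is phloretin A1, which already holds the whole C6–C3–C6 chain and every oxygen. Its two non-chelated hydroxyls would be etherified with a tertiary propargylic electrophile to give A2.
- Forward key step: heating A2 should cause, on each ring, an aryl propargyl Claisen shift, a 1,5-hydrogen shift and an oxa-6π closure, giving bis-chromene A3. Hydrogenation of both C3=C4 bonds would then give 12.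
- In favour: A1 is cheap, and the A-ring regiochemistry is set by the oxygen that carries the propargyl group. Every operation is of an established type. On precedent this plan is better than the chosen one.
- Against: four phenols compete for a hindered electrophile that also eliminates easily, so the selective double O-alkylation is the weak point. A3 is two oxidation levels above 12, and its reduction must spare the aryl ketone. The cascade also needs high temperature on a free acylphloroglucinol.
- Comparison: structurally, Alternative 1 makes the pyrans last on a finished chain, whereas the chosen plan makes the pyrans first and the two C–O bonds last. Mechanistically, a thermal pericyclic cascade with built-in regiocontrol stands against a catalytic C–H oxidation steered by the carbonyl. In step count it is the equal of the chosen route or slightly better (three steps from A1 against four). The chosen route avoids selective alkylation of a polyphenol and any redox correction, but pays with an unproven step.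

**Alternative 2:** The cut is made at both ends of the two-carbon bridge, the C(=O)–Cα bond and the Cβ–aryl bond to C6 of the B ring. This leaves the A-ring aroyl chloride A6, a vinyl unit and the B-ring aryl-9-BBN A4.
- Forward key step: A4 and a vinyl-metal reagent form the ate complex A5. Under nickel catalysis the acyl group of A6 bonds to the terminal vinyl carbon while the chroman-6-yl group shifts from boron to the internal carbon. Protodeboronation in the same flask would leave ketone A7, and hydrogenolysis of the benzyl ethers would give 12.
- In favour: two skeletal C–C bonds form in one three-component operation. The A-ring oxygens are present from the start, so no electron-rich arene has to face an oxidant; on this point it is better than the chosen plan.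
- Against: A6 is a doubly ortho-substituted aroyl chloride, expected to be slow in acyl transfer and prone to decarbonylation. Its preparation brings back the 6- versus 8-carbonyl problem on a phloroglucinol and needs protection. The benzylic boron intermediate must be protodeboronated without enolate side reactions, and two deprotections follow.
- Comparison: structurally it builds the bridge, not the rings or the oxygens. Mechanistically a 1,2-metalate shift replaces directed C–H oxidation, and both are modern catalytic steps applied beyond their usual substrates. In step count it is clearly longer, because A6 alone should need more steps than the whole chosen route.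

**Alternative 3:** The cut lies inside the A-ring benzene, at the C6–C5 bond (C1′–C2′). The ring is traced back to pyranopyranone A9, which would come from lateral metalation of A8 and acylation with an activated derivative of 7.
- Forward key step: methoxide opens the enol lactone of A9 to a methyl ester and a triketide chain. The carbon between the two ketones attacks the ester (Claisen condensation), and aromatisation gives chromene A10 with the 2H-pyran untouched. Hydrogenation of C3=C4 would give 12.
- In favour: the pyran oxygen is placed para to the acyl group before the benzene ring exists, so no 6-acyl/8-acyl ambiguity can arise. On regiochemical certainty it is the equal of the chosen plan, and it needs no metal catalyst and no oxidant.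
- Against: A9 is not simple. The acylation leaves an acidic β-diketone that quenches the anion. The opened triketo ester can also close by aldol condensation to a resorcylate instead of the acylphloroglucinol. A final hydrogenation is still needed.
- Comparison: structurally it is the only plan that builds the aromatic ring. Mechanistically it relies on carbonyl condensation with a chemoselectivity question (Claisen versus aldol) instead of a site-selectivity question. In step count it is longer, about five operations beyond 7, which the chosen route also needs.

Key step: step 4

## Route

Step 1
Reactants: 1 phenol; 2 isoprene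
Product: 4 2,2-dimethylchroman, via 2-prenylphenol 3 (not isolated)
Conditions: Amberlyst 15, heptane–THF, 60 °C (sealed), 1 in excess; 2 M NaOH wash; distil
Reagents that add atoms: none
Why: Acid-catalysed Friedel–Crafts prenylation of the phenol ortho position by the isoprene-derived allylic cation, followed by Markovnikov intramolecular hydroalkoxylation, is a known phenol–diene chroman annulation. Excess 1 limits double alkylation, and the neutral ether 4 is freed from phenolic by-products (unreacted 1, para-prenylated material) by the alkaline wash.

Step 2
Reactants: 5 3-(4-hydroxyphenyl)propanoic acid; 2 isoprene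
Product: 7 3-(2,2-dimethylchroman-6-yl)propanoic acid, via prenylphenol acid 6 (not isolated)
Conditions: Amberlyst 15, THF–heptane, 60 °C (sealed); then 1 M NaOH, rt; H3O+
Reagents that add atoms: none
Why: The same chroman annulation on a para-blocked phenol, so only ortho attack is possible and a single regioisomer should form. Any allylic ester formed reversibly at the carboxyl group is cleaved in the hydroxide work-up, and acid–base extraction isolates 7.

Step 3
Reactants: 7 3-(2,2-dimethylchroman-6-yl)propanoic acid; 4 2,2-dimethylchroman
Product: 9 1,3-bis(2,2-dimethylchroman-6-yl)propan-1-one, via mixed anhydride 8 (not isolated)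
Conditions: TFAA, 85% H3PO4 (cat.), CH2Cl2, 0 °C → rt; 4 (1.5 equiv)
Reagents that add atoms: none
Why: Friedel–Crafts acylation through the acyl trifluoroacetate should attack 4 at C6, para to the ring oxygen, the ortho position C8 being more hindered. Ring closure of 8 to an indanone would have to occur meta to its own ether oxygen and should be outrun by the intermolecular reaction with excess 4. No metal halide Lewis acid is present that could open the tertiary ethers.

Step 4
Reactants: 9 1,3-bis(2,2-dimethylchroman-6-yl)propan-1-one
Product: 12 1-(5,7-dihydroxy-2,2-dimethylchroman-6-yl)-3-(2,2-dimethylchroman-6-yl)propan-1-one (target), via monotrifluoroacetate 10 (not isolated), via bis(trifluoroacetate) 11 (not isolated)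
Conditions: Pd(TFA)2 (10 mol%), K2S2O8 (5 equiv, portionwise), TFA/TFAA 9:1, 50 °C; then H2O–THF, rt
Reagents that add atoms: trifluoroacetic acid, OC(=O)C(F)(F)F (source of the two phenolic oxygens)
Why: Proposed new method: the carbonyl oxygen of 9 binds Pd(II) trifluoroacetate and directs carboxylate-assisted cyclopalladation of an ortho C–H bond, expected first at the less hindered C7; persulfate oxidises the five-membered palladacycle to a high-valent aryl–Pd trifluoroacetate, and C–O reductive elimination gives 10 and returns Pd(II). Because TFAA keeps the new oxygen as a trifluoroacetate ester, it neither chelates the carbonyl nor exposes a free phenol, so the ketone can turn and direct a second cycle at C5, the carbon flanked by the C4 methylene, to give 11; aqueous work-up hydrolyses both esters to 12. The closest known reaction type is Pd(II)- or Ru(II)-catalysed ketone-directed ortho C–H hydroxylation of aryl ketones in TFA/TFAA with persulfate or iodine(III) oxidants, established for one unhindered ortho position; the twofold reaction, the second event at a 1,2,3-trisubstituted site, and the tolerance of two alkyl aryl ether rings are the unproven extensions. No ring is closed and no stereocentre is formed. The selectivity needed is for C5 and C7 of the A ring over C8 and over every position of the B ring; it rests on the fact that only the A ring carries a coordinating group and that both of its ortho positions are wanted, whereas the B ring could be metalated only through a seven-membered chelate or by slower undirected attack. Persulfate is preferred to an iodine(III) oxidant, which would be expected to oxygenate the enolisable CH2 next to the ketone and to oxidise the electron-rich B ring directly; portionwise addition at moderate temperature is intended to limit sulfate-radical attack at the benzylic positions.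

## Compound list

1 | phenol | Oc1ccccc1 | starting material
2 | isoprene | C=CC(C)=C | starting material
3 | 2-(3-methylbut-2-en-1-yl)phenol | CC(C)=CCc1ccccc1O | intermediate (not isolated)
4 | 2,2-dimethylchroman | CC1(C)CCc2ccccc2O1 | intermediate
5 | 3-(4-hydroxyphenyl)propanoic acid | O=C(O)CCc1ccc(O)cc1 | starting material
6 | 3-[4-hydroxy-3-(3-methylbut-2-en-1-yl)phenyl]propanoic acid | CC(C)=CCc1cc(CCC(=O)O)ccc1O | intermediate (not isolated)
7 | 3-(2,2-dimethylchroman-6-yl)propanoic acid | O=C(O)CCc1ccc2OC(C)(C)CCc2c1 | intermediate
8 | 3-(2,2-dimethylchroman-6-yl)propanoic trifluoroacetic anhydride | O=C(CCc1ccc2OC(C)(C)CCc2c1)OC(=O)C(F)(F)F | intermediate (not isolated)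
9 | 1,3-bis(2,2-dimethylchroman-6-yl)propan-1-one | O=C(CCc1ccc2OC(C)(C)CCc2c1)c1ccc2OC(C)(C)CCc2c1 | intermediate
10 | 6-[3-(2,2-dimethylchroman-6-yl)propanoyl]-2,2-dimethylchroman-7-yl trifluoroacetate | O=C(CCc1ccc2OC(C)(C)CCc2c1)c1cc2CCC(C)(C)Oc2cc1OC(=O)C(F)(F)F | intermediate (not isolated)
11 | 6-[3-(2,2-dimethylchroman-6-yl)propanoyl]-2,2-dimethylchroman-5,7-diyl bis(trifluoroacetate) | O=C(CCc1ccc2OC(C)(C)CCc2c1)c1c(OC(=O)C(F)(F)F)cc2OC(C)(C)CCc2c1OC(=O)C(F)(F)F | intermediate (not isolated)
12 | 1-(5,7-dihydroxy-2,2-dimethylchroman-6-yl)-3-(2,2-dimethylchroman-6-yl)propan-1-one | CC1(C)CCc2cc(CCC(=O)c3c(O)cc4c(c3O)CCC(C)(C)O4)ccc2O1 | target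

## Step count and least certain steps

Total: 4 steps. Longest linear sequence: 3 steps (5 → 7 → 9 → 12, or 1 → 4 → 9 → 12).

**Step 4 (key step, proposed new method).** The most likely failure is stalling after the first oxygenation, because cyclometalation at C5 next to the C4 methylene is slow. Oxidative degradation may then take over: sulfate-radical attack at the benzylic carbons, or undirected oxidation of the electron-rich B ring.
The fallback uses only known reaction types, sets out from 7 and comes back to the route at 12.
- Friedel–Crafts acylation of phloroglucinol with 7 (BF3·OEt2, 80–90 °C) should give 3-(2,2-dimethylchroman-6-yl)-1-(2,4,6-trihydroxyphenyl)propan-1-one F1.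
- Alkylation of its one non-chelated hydroxyl, para to the acyl group, with 3-chloro-3-methylbut-1-yne (K2CO3, KI, cat. CuI, acetone) should give 1-[2,6-dihydroxy-4-(2-methylbut-3-yn-2-yloxy)phenyl]-3-(2,2-dimethylchroman-6-yl)propan-1-one F2.
- Heating (N,N-diethylaniline, 150–190 °C) should bring about the propargyl Claisen shift, 1,5-hydrogen shift and oxa-6π closure to 1-(5,7-dihydroxy-2,2-dimethyl-2H-chromen-6-yl)-3-(2,2-dimethylchroman-6-yl)propan-1-one F3, the same compound as A10. The oxygen that carried the propargyl group becomes O1, which fixes the 6-acyl pattern.
- Hydrogenation (H2, Pd/C, EtOAc, rt) of the chromene double bond should give 12.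

**Step 3.** The activated acid may cyclise onto its own ring to an indanone, acylation may occur partly at C8, or the acid medium may open a tertiary ether; all three lower the yield of the para ketone.
The fallback reverses the polarity, sets out from 4 and 7 and comes back at 9.
- 4 is brominated para to oxygen (NBS, MeCN, 0 °C) to 6-bromo-2,2-dimethylchroman F4.
- 7 is converted (CDI, then MeNHOMe·HCl) into N-methoxy-N-methyl-3-(2,2-dimethylchroman-6-yl)propanamide F5.
- Bromine–lithium exchange on F4 (n-BuLi, THF, −78 °C) gives (2,2-dimethylchroman-6-yl)lithium F6, which adds to F5 and should give 9 on aqueous NH4Cl work-up.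

**Step 1.** Para C-prenylation and double alkylation may compete with ortho attack on the unsubstituted phenol, and isoprene may oligomerise, so that 4 is formed in poor yield.
The fallback fixes the ortho regiochemistry by a sigmatropic shift, sets out from 1 and comes back at 4.
- O-alkylation of 1 with 3-chloro-3-methylbut-1-yne (K2CO3, KI, cat. CuI, acetone) gives (2-methylbut-3-yn-2-yl)oxybenzene F7.
- Thermal Claisen cascade (N,N-diethylaniline, 190 °C) gives 2,2-dimethyl-2H-chromene F8.
- Hydrogenation (H2, Pd/C, EtOAc) gives 4.

**Step 2.** The free carboxyl group may capture the allylic cation (ester formation that consumes isoprene), and cyclisation of the prenylated phenol may be incomplete in the donor solvent needed to dissolve 5.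
The fallback builds the acid chain on the finished chroman, sets out from 4 and comes back at 7.
- Rieche formylation of 4 (Cl2CHOMe, TiCl4, CH2Cl2, 0 °C) gives 2,2-dimethylchroman-6-carbaldehyde F9.
- Knoevenagel–Doebner condensation (malonic acid, pyridine, cat. piperidine, 90 °C) gives (E)-3-(2,2-dimethylchroman-6-yl)prop-2-enoic acid F10.
- Hydrogenation (H2, Pd/C, EtOAc) gives 7.

## Further compounds

F1 | step 4 | 3-(2,2-dimethylchroman-6-yl)-1-(2,4,6-trihydroxyphenyl)propan-1-one | O=C(CCc1ccc2OC(C)(C)CCc2c1)c1c(O)cc(O)cc1O
F2 | step 4 | 1-[2,6-dihydroxy-4-(2-methylbut-3-yn-2-yloxy)phenyl]-3-(2,2-dimethylchroman-6-yl)propan-1-one | O=C(CCc1ccc2OC(C)(C)CCc2c1)c1c(O)cc(OC(C)(C)C#C)cc1O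
F3 | step 4 | 1-(5,7-dihydroxy-2,2-dimethyl-2H-chromen-6-yl)-3-(2,2-dimethylchroman-6-yl)propan-1-one | O=C(CCc1ccc2OC(C)(C)CCc2c1)c1c(O)cc2OC(C)(C)C=Cc2c1O
F4 | step 3 | 6-bromo-2,2-dimethylchroman | CC1(C)CCc2cc(Br)ccc2O1
F5 | step 3 | N-methoxy-N-methyl-3-(2,2-dimethylchroman-6-yl)propanamide | CON(C)C(=O)CCc1ccc2OC(C)(C)CCc2c1
F6 | step 3 | (2,2-dimethylchroman-6-yl)lithium | [Li]c1ccc2OC(C)(C)CCc2c1
F7 | step 1 | (2-methylbut-3-yn-2-yl)oxybenzene | C#CC(C)(C)Oc1ccccc1
F8 | step 1 | 2,2-dimethyl-2H-chromene | CC1(C)C=Cc2ccccc2O1
F9 | step 2 | 2,2-dimethylchroman-6-carbaldehyde | O=Cc1ccc2OC(C)(C)CCc2c1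
F10 | step 2 | (E)-3-(2,2-dimethylchroman-6-yl)prop-2-enoic acid | OC(=O)/C=C/c1ccc2OC(C)(C)CCc2c1
A1 | alternative 1 | phloretin, 3-(4-hydroxyphenyl)-1-(2,4,6-trihydroxyphenyl)propan-1-one | O=C(CCc1ccc(O)cc1)c1c(O)cc(O)cc1O
A2 | alternative 1 | 1-[2,6-dihydroxy-4-(2-methylbut-3-yn-2-yloxy)phenyl]-3-[4-(2-methylbut-3-yn-2-yloxy)phenyl]propan-1-one | O=C(CCc1ccc(OC(C)(C)C#C)cc1)c1c(O)cc(OC(C)(C)C#C)cc1O
A3 | alternative 1 | 1-(5,7-dihydroxy-2,2-dimethyl-2H-chromen-6-yl)-3-(2,2-dimethyl-2H-chromen-6-yl)propan-1-one | O=C(CCc1ccc2OC(C)(C)C=Cc2c1)c1c(O)cc2OC(C)(C)C=Cc2c1O
A4 | alternative 2 | 9-(2,2-dimethylchroman-6-yl)-9-borabicyclo[3.3.1]nonane | CC1(C)CCc2cc(ccc2O1)B1C2CCCC1CCC2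
A5 | alternative 2 | lithium 9-(2,2-dimethylchroman-6-yl)-9-vinyl-9-boratabicyclo[3.3.1]nonane | [Li+].C=C[B-]1(c2ccc3OC(C)(C)CCc3c2)C2CCCC1CCC2
A6 | alternative 2 | 5,7-bis(benzyloxy)-2,2-dimethylchroman-6-carbonyl chloride | O=C(Cl)c1c(OCc2ccccc2)cc2OC(C)(C)CCc2c1OCc1ccccc1
A7 | alternative 2 | 1-[5,7-bis(benzyloxy)-2,2-dimethylchroman-6-yl]-3-(2,2-dimethylchroman-6-yl)propan-1-one | O=C(CCc1ccc2OC(C)(C)CCc2c1)c1c(OCc2ccccc2)cc2OC(C)(C)CCc2c1OCc1ccccc1
A8 | alternative 3 | 2,2,7-trimethyl-2H,5H-pyrano[4,3-b]pyran-5-one | CC1=CC2=C(C=CC(C)(C)O2)C(=O)O1
A9 | alternative 3 | 7-[4-(2,2-dimethylchroman-6-yl)-2-oxobutyl]-2,2-dimethyl-2H,5H-pyrano[4,3-b]pyran-5-one | CC1(C)C=CC2=C(O1)C=C(CC(=O)CCc1ccc3OC(C)(C)CCc3c1)OC2=O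
A10 | alternative 3 | 1-(5,7-dihydroxy-2,2-dimethyl-2H-chromen-6-yl)-3-(2,2-dimethylchroman-6-yl)propan-1-one | O=C(CCc1ccc2OC(C)(C)CCc2c1)c1c(O)cc2OC(C)(C)C=Cc2c1O
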